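**Plan**

- Retrosynthesis: the two MOM (methoxymethyl) ethers come off last, then the lactone is cut at C3–C4 and O1–C2. This works because, in the chroman-2-one (O1, C2–C4, C4a, C5–C8, C8a), the benzhydryl carbon C4 sits on C4a directly beside the oxygen-bearing C8a. C4/C4a/C8a/O1 are therefore a latent o-quinone methide (C4=C4a exocyclic, C8a=O1) that an acetate enolate can bridge.
- The quinone methide goes back to a benzylic sulfone, then to C4–Ph (Grignard), C4a–C4 (formylation), C6–prenyl (aryl prenyl ether, para-Claisen–Cope) and C8–benzoyl (Friedel–Crafts on phloroglucinol).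
- Forward: the benzene ring is dressed first (benzoyl, two MOM ethers, prenyl, formyl, phenyl carbinol, sulfone). The lactone ring, the only ring made, closes in the annulation, and deprotection ends the route.
- Stereochemistry: the single stereocentre C4 (R) is set in the annulation by a chiral N-heterocyclic carbene bound to the acetate enolate. The racemic sulfone converges through the planar quinone methide.

Key step: step 8

Assumption: the sense of induction of the triazolium catalyst on this quinone methide cannot be assigned in advance. The (5aS,10bR) salt is written, and its commercially available mirror image is to be used if a first run favours the 4S lactone. Prenyl = 3-methylbut-2-en-1-yl.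

**Step 1**
Reactants: 1 phloroglucinol; 2 benzoyl chloride
Product: 3 2,4,6-trihydroxybenzophenone
Conditions: AlCl3 (4 equiv), PhNO2, 60 °C; ice/aq. HCl
Reagents that add atoms: none
Why: Friedel–Crafts C-acylation of the very electron-rich triol should stop at the mono-ketone with one equivalent of 2, because the first benzoyl group, complexed to aluminium, deactivates the ring.

**Step 2**
Reactants: 3 2,4,6-trihydroxybenzophenone
Product: 4 [2-hydroxy-4,6-bis(methoxymethoxy)phenyl](phenyl)methanone
Conditions: MOMCl (2.2 equiv), i-Pr2NEt (3 equiv), CH2Cl2, 0 °C → rt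
Reagents that add atoms: chloromethyl methyl ether (MOMCl), COCCl
Why: Williamson-type O-alkylation takes the para and one ortho hydroxyl, while the last ortho hydroxyl is held in a hydrogen bond to the ketone and stays free, the usual chelation-controlled outcome for 2,4,6-trihydroxyaryl ketones.

**Step 3**
Reactants: 4 [2-hydroxy-4,6-bis(methoxymethoxy)phenyl](phenyl)methanone; 5 prenyl bromide
Product: 6 {2,4-bis(methoxymethoxy)-6-[(3-methylbut-2-en-1-yl)oxy]phenyl}(phenyl)methanone
Conditions: K2CO3 (2 equiv), DMF, rt → 50 °C
Reagents that add atoms: none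
Why: Williamson ether synthesis; in a dipolar aprotic solvent the potassium phenoxide should react at oxygen with the primary allylic bromide (SN2) to give the aryl prenyl ether needed for the sigmatropic relay.

**Step 4**
Reactants: 6 {2,4-bis(methoxymethoxy)-6-[(3-methylbut-2-en-1-yl)oxy]phenyl}(phenyl)methanone
Product: 9 [6-hydroxy-2,4-bis(methoxymethoxy)-3-(3-methylbut-2-en-1-yl)phenyl](phenyl)methanone, via ortho-dienone 7 (not isolated), via para-dienone 8 (not isolated)
Conditions: PhNEt2, 200 °C, sealed tube, Ar
Reagents that add atoms: none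
Why: para-Claisen–Cope sequence: aromatic Claisen rearrangement to the free ortho carbon gives 7 with a reversed 1,1-dimethylallyl unit, a Cope rearrangement carries it to the carbon para to the ether oxygen (between the two MOM ethers) as a normal prenyl group in 8, and tautomerisation restores the chelated phenol, a course precedented for 2-acyl-3,5-dialkoxyphenyl prenyl ethers.

**Step 5**
Reactants: 9 [6-hydroxy-2,4-bis(methoxymethoxy)-3-(3-methylbut-2-en-1-yl)phenyl](phenyl)methanone; 10 paraformaldehyde
Product: 12 3-benzoyl-2-hydroxy-4,6-bis(methoxymethoxy)-5-(3-methylbut-2-en-1-yl)benzaldehyde, via benzylic alcohol 11 (not isolated)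
Conditions: MgCl2 (3 equiv), Et3N (6 equiv), MeCN, reflux; aq. citric acid work-up
Reagents that add atoms: none
Why: magnesium-mediated ortho-formylation (Casnati–Skattebøl reaction): the magnesium phenoxide should deliver formaldehyde to the only unsubstituted ring carbon, which is ortho to the phenol and activated by three oxygen donors, and the benzylic alkoxide 11 is oxidised by hydride transfer to a second formaldehyde in a non-acidic medium that spares the MOM ethers and the prenyl group.

**Step 6**
Reactants: 12 3-benzoyl-2-hydroxy-4,6-bis(methoxymethoxy)-5-(3-methylbut-2-en-1-yl)benzaldehyde; 13 phenylmagnesium bromide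
Product: 14 {2-hydroxy-3-[hydroxy(phenyl)methyl]-4,6-bis(methoxymethoxy)-5-(3-methylbut-2-en-1-yl)phenyl}(phenyl)methanone (racemic)
Conditions: PhMgBr (2.5 equiv), THF, −78 → −20 °C; sat. aq. NH4Cl; used crude
Reagents that add atoms: none
Why: Grignard addition; the first equivalent forms the magnesium phenoxide and the second should add to the aldehyde, which is far more electrophilic than the twisted, di-ortho-substituted diaryl ketone deactivated by the neighbouring phenoxide, and the racemic carbinol is acceptable because its configuration is erased in step 8.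

**Step 7**
Reactants: 14 {2-hydroxy-3-[hydroxy(phenyl)methyl]-4,6-bis(methoxymethoxy)-5-(3-methylbut-2-en-1-yl)phenyl}(phenyl)methanone
Product: 15 {2-hydroxy-4,6-bis(methoxymethoxy)-5-(3-methylbut-2-en-1-yl)-3-[(4-methylbenzenesulfonyl)(phenyl)methyl]phenyl}(phenyl)methanone (racemic)
Conditions: p-TolSO2H (1.5 equiv), CH2Cl2, 0 °C → rt
Reagents that add atoms: 4-methylbenzenesulfinic acid (p-TolSO2H), Cc1ccc(cc1)S(=O)O
Why: acid-promoted SN1-type substitution of an o-hydroxybenzhydrol by sulfinate at sulfur, the standard entry to 2-(1-sulfonylalkyl)phenols; three oxygen donors should allow ionisation under the weak sulfinic acid alone, which aryl MOM ethers tolerate, and with every ring carbon substituted no Friedel–Crafts self-condensation is possible.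

**Step 8**
Reactants: 15 {2-hydroxy-4,6-bis(methoxymethoxy)-5-(3-methylbut-2-en-1-yl)-3-[(4-methylbenzenesulfonyl)(phenyl)methyl]phenyl}(phenyl)methanone; 16 4-nitrophenyl acetate
Product: 18 (4R)-8-benzoyl-5,7-bis(methoxymethoxy)-6-(3-methylbut-2-en-1-yl)-4-phenylchroman-2-one, via o-quinone methide 17 (not isolated)
Conditions: (5aS,10bR)-2-(2,4,6-trimethylphenyl)-5a,10b-dihydro-4H,6H-indeno[2,1-b][1,2,4]triazolo[4,3-d][1,4]oxazin-2-ium chloride (20 mol %), Cs2CO3 (2.5 equiv), 16 (2.5 equiv, added slowly), 4 Å MS, THF, 0 °C → rt
Reagents that add atoms: none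
Why: Cs2CO3 deprotonates the phenol of 15 and expels p-toluenesulfinate to give the o-quinone methide 17, while the free triazolylidene is acylated by 16 and the acetyl azolium is deprotonated to a chiral azolium enolate; the enolate carbon adds in Michael fashion to the exocyclic carbon of 17 (C3–C4 bond, ring re-aromatised), and the released phenoxide then attacks the acyl azolium carbonyl (O1–C2 bond) and frees the carbene. The closest known reaction type is the carbene-catalysed formal [4+2] annulation of in situ o-quinone methides with azolium enolates to 3,4-dihydrocoumarins, and generation of the parent acetate enolate from 4-nitrophenyl acetate is known from annulations with enones and unsaturated imines. The lactone ring closes by a 6-exo-trig acyl substitution. C4 is the only new stereocentre and is controlled by the aminoindanol-derived catalyst, whose indane wall shields one face of the bound enolate so that one enantiotopic face of the planar quinone methide is attacked; both enantiomers of racemic 15 pass through the same achiral 17. The step needs C–C bond formation to win over O-acetylation and needs a single lactonisation site: the hindered phenoxide, if acetylated, is itself an activated aryl ester that can return the acyl group to the carbene, and O5 and O7 are blocked as MOM ethers so that only O1, the oxygen flanked by the benzoyl group, can close the ring.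

**Step 9**
Reactants: 18 (4R)-8-benzoyl-5,7-bis(methoxymethoxy)-6-(3-methylbut-2-en-1-yl)-4-phenylchroman-2-one
Product: 19 (4R)-8-benzoyl-5,7-dihydroxy-6-(3-methylbut-2-en-1-yl)-4-phenylchroman-2-one
Conditions: ZnBr2 (2.2 equiv), n-PrSH (4.5 equiv), CH2Cl2, 0 °C, short reaction time
Reagents that add atoms: none
Why: Lewis-acid-assisted cleavage of the two aryl methoxymethyl acetals with a soft thiol as formaldehyde acceptor (MOM deprotection); the medium is anhydrous, mildly acidic and free of oxygen nucleophiles, so the lactone should not open and re-close onto O5, the prenyl group should not cyclise onto the new phenols, and C4, which carries no acidic or ionisable bond, keeps its configuration.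

**Compound list**

1 | phloroglucinol (benzene-1,3,5-triol) | Oc1cc(O)cc(O)c1 | starting material
2 | benzoyl chloride | O=C(Cl)c1ccccc1 | starting material
3 | 2,4,6-trihydroxybenzophenone | O=C(c1ccccc1)c1c(O)cc(O)cc1O | intermediate
4 | [2-hydroxy-4,6-bis(methoxymethoxy)phenyl](phenyl)methanone | O=C(c1ccccc1)c1c(O)cc(OCOC)cc1OCOC | intermediate
5 | prenyl bromide (1-bromo-3-methylbut-2-ene) | CC(C)=CCBr | starting material
6 | {2,4-bis(methoxymethoxy)-6-[(3-methylbut-2-en-1-yl)oxy]phenyl}(phenyl)methanone | O=C(c1ccccc1)c1c(OCC=C(C)C)cc(OCOC)cc1OCOC | intermediate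
7 | ortho-dienone, 2-benzoyl-3,5-bis(methoxymethoxy)-6-(2-methylbut-3-en-2-yl)cyclohexa-2,4-dien-1-one (racemic, not isolated) | O=C1C(C(C)(C)C=C)C(OCOC)=CC(OCOC)=C1C(=O)c1ccccc1 | intermediate
8 | para-dienone, 2-benzoyl-3,5-bis(methoxymethoxy)-4-(3-methylbut-2-en-1-yl)cyclohexa-2,5-dien-1-one (not isolated) | O=C1C=C(OCOC)C(CC=C(C)C)C(OCOC)=C1C(=O)c1ccccc1 | intermediate
9 | [6-hydroxy-2,4-bis(methoxymethoxy)-3-(3-methylbut-2-en-1-yl)phenyl](phenyl)methanone (prenyl between the two MOM ethers, free hydroxyl ortho to benzoyl, one ring CH next to that hydroxyl) | O=C(c1ccccc1)c1c(O)cc(OCOC)c(CC=C(C)C)c1OCOC | intermediate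
10 | paraformaldehyde (written as the formaldehyde unit) | C=O | starting material
11 | benzylic alcohol, [2-hydroxy-3-(hydroxymethyl)-4,6-bis(methoxymethoxy)-5-(3-methylbut-2-en-1-yl)phenyl](phenyl)methanone (as magnesium salt, not isolated) | OCc1c(O)c(C(=O)c2ccccc2)c(OCOC)c(CC=C(C)C)c1OCOC | intermediate
12 | 3-benzoyl-2-hydroxy-4,6-bis(methoxymethoxy)-5-(3-methylbut-2-en-1-yl)benzaldehyde | O=Cc1c(O)c(C(=O)c2ccccc2)c(OCOC)c(CC=C(C)C)c1OCOC | intermediate
13 | phenylmagnesium bromide | Br[Mg]c1ccccc1 | starting material
14 | {2-hydroxy-3-[hydroxy(phenyl)methyl]-4,6-bis(methoxymethoxy)-5-(3-methylbut-2-en-1-yl)phenyl}(phenyl)methanone (racemic) | OC(c1ccccc1)c1c(O)c(C(=O)c2ccccc2)c(OCOC)c(CC=C(C)C)c1OCOC | intermediate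
15 | {2-hydroxy-4,6-bis(methoxymethoxy)-5-(3-methylbut-2-en-1-yl)-3-[(4-methylbenzenesulfonyl)(phenyl)methyl]phenyl}(phenyl)methanone (racemic) | Cc1ccc(cc1)S(=O)(=O)C(c1ccccc1)c1c(O)c(C(=O)c2ccccc2)c(OCOC)c(CC=C(C)C)c1OCOC | intermediate
16 | 4-nitrophenyl acetate | CC(=O)Oc1ccc(cc1)[N+](=O)[O-] | starting material
17 | o-quinone methide, 2-benzoyl-6-benzylidene-3,5-bis(methoxymethoxy)-4-(3-methylbut-2-en-1-yl)cyclohexa-2,4-dien-1-one (not isolated) | O=C1C(=Cc2ccccc2)C(OCOC)=C(CC=C(C)C)C(OCOC)=C1C(=O)c1ccccc1 | intermediate
18 | (4R)-8-benzoyl-5,7-bis(methoxymethoxy)-6-(3-methylbut-2-en-1-yl)-4-phenylchroman-2-one | CC(C)=CCc1c(OCOC)c(C(=O)c2ccccc2)c2c(c1OCOC)[C@@H](c1ccccc1)CC(=O)O2 | intermediate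
19 | (4R)-8-benzoyl-5,7-dihydroxy-6-(3-methylbut-2-en-1-yl)-4-phenylchroman-2-one (CNP0337570.1) | CC(C)=CCc1c(O)c(C(=O)c2ccccc2)c2c(c1O)[C@@H](c1ccccc1)CC(=O)O2 | target

**Count and risks**

Total step count: 9. Longest linear sequence: 9 steps (1 → 19).

Steps most likely to fail:

1. Step 8. The small, unsubstituted azolium enolate may capture the donor-stabilised quinone methide too slowly, since its exocyclic carbon is crowded by the C5 MOM ether. O-acetylation of the phenoxide and consumption of the ester would then take over, and facial discrimination may be poor, also because of a mixture of exocyclic alkene geometries. The fallback keeps the same two bond formations but uses hydrogen-bonding catalysis and a malonate surrogate. It sets out from 15 and returns at 18. Sulfone 15 is stirred with Meldrum's acid and the bifunctional squaramide 3-{[3,5-bis(trifluoromethyl)phenyl]amino}-4-[(6′-methoxycinchonan-9-yl)amino]cyclobut-3-ene-1,2-dione (the 9-epi-quinine- or 9-epi-quinidine-derived pseudo-enantiomer, whichever gives 4R) in toluene over aq. NaHCO3. Conjugate addition to the quinone methide released in situ should give 5-{(R)-[3-benzoyl-2-hydroxy-4,6-bis(methoxymethoxy)-5-(3-methylbut-2-en-1-yl)phenyl](phenyl)methyl}-2,2-dimethyl-1,3-dioxane-4,6-dione F1. On warming in toluene the phenol opens the dioxanedione with loss of acetone to (4R)-8-benzoyl-5,7-bis(methoxymethoxy)-6-(3-methylbut-2-en-1-yl)-2-oxo-4-phenylchroman-3-carboxylic acid F2, which decarboxylates to 18.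

2. Step 4. The rearrangement may stop after the ortho-Claisen shift, with tautomerisation to the reverse-prenyl phenol at the wrong carbon, or the prenyl ether and MOM groups may be lost thermally. The fallback places the prenyl group by direct C-alkylation of a fully acylated phloroglucinol. It sets out from 1 and returns at 14. Phloroglucinol 1 is benzoylated twice with 2 (AlCl3, PhNO2, higher temperature) to (2,4,6-trihydroxy-1,3-phenylene)bis(phenylmethanone) F3. C-prenylation with 5 at the last ring carbon (aq. KOH) gives [2,4,6-trihydroxy-5-(3-methylbut-2-en-1-yl)-1,3-phenylene]bis(phenylmethanone) F4. MOMCl/i-Pr2NEt protects the two hydroxyls flanking the prenyl group and leaves the doubly chelated hydroxyl between the ketones free, giving [2-hydroxy-4,6-bis(methoxymethoxy)-5-(3-methylbut-2-en-1-yl)-1,3-phenylene]bis(phenylmethanone) F5. One of the two equivalent ketones is then reduced with NaBH4 (1 equiv, low temperature) to 14. The regioselectivity of the MOM protection and the mono-reduction are the open points of this path.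

3. Step 5. Formylation may stall because the magnesium phenoxide is locked in a chelate with the benzoyl oxygen and the free carbon is flanked by two oxygen substituents. The fallback skips the aldehyde and the carbinol. It sets out from 9 and returns at 15. Phenol 9 is condensed with benzaldehyde and p-TolSO2H in CH2Cl2 in a three-component Mannich-type sulfonylalkylation, known for electron-rich phenols, which installs the benzylic carbon, its phenyl group and the sulfone in one operation. No new compound is made on this path.

**Further compounds**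

F1 | step 8 | 5-{(R)-[3-benzoyl-2-hydroxy-4,6-bis(methoxymethoxy)-5-(3-methylbut-2-en-1-yl)phenyl](phenyl)methyl}-2,2-dimethyl-1,3-dioxane-4,6-dione | CC(C)=CCc1c(OCOC)c(C(=O)c2ccccc2)c(O)c(c1OCOC)[C@@H](c1ccccc1)C1C(=O)OC(C)(C)OC1=O
F2 | step 8 | (4R)-8-benzoyl-5,7-bis(methoxymethoxy)-6-(3-methylbut-2-en-1-yl)-2-oxo-4-phenylchroman-3-carboxylic acid (C3 epimers) | CC(C)=CCc1c(OCOC)c(C(=O)c2ccccc2)c2c(c1OCOC)[C@@H](c1ccccc1)C(C(=O)O)C(=O)O2
F3 | step 4 | (2,4,6-trihydroxy-1,3-phenylene)bis(phenylmethanone) | O=C(c1ccccc1)c1c(O)cc(O)c(C(=O)c2ccccc2)c1O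
F4 | step 4 | [2,4,6-trihydroxy-5-(3-methylbut-2-en-1-yl)-1,3-phenylene]bis(phenylmethanone) | O=C(c1ccccc1)c1c(O)c(CC=C(C)C)c(O)c(C(=O)c2ccccc2)c1O
F5 | step 4 | [2-hydroxy-4,6-bis(methoxymethoxy)-5-(3-methylbut-2-en-1-yl)-1,3-phenylene]bis(phenylmethanone) | O=C(c1ccccc1)c1c(OCOC)c(CC=C(C)C)c(OCOC)c(C(=O)c2ccccc2)c1O
F0 | step 5 | none | none
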